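**Retrosynthetic overview**

1. Target ⇐ C3 PMB ether with an inverted C8 alcohol (Mitsunobu angeloylation, then DDQ) ⇐ trans-fused α-methylene lactone built on a ring (E)-C6=C7 alkene (epoxidation, Pd/formate hydrogenolysis of the vinyl epoxide, SeO2 then MnO2).
2. Ten-membered ring ⇐ anionic oxy-Cope rearrangement of a trans-1,2-dialkenylcyclohexanol (forms C8–C9, sets C8 and the (6E)-alkene); the resulting C1/C10 enolate is hydroxylated and acetylated in the same flask (sets C10).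
3. Cyclohexanol ⇐ isopropenyl addition to a 2-dienylcyclohexanone ⇐ Pd α-alkenylation of a (3S,4S)-ketone with a bromodiene made from prenal.
4. (3S,4S)-Ketone ⇐ (S)-carvone (dissolving-metal reduction, PMB protection, Criegee removal of the isopropenyl group).
5. Ring order: six-membered ring (bought) → ten-membered carbocycle (oxy-Cope) → γ-lactone.

Assumption: germacrane numbering of the target is used for all carbons (ring C1–C10; C11 on C7 carrying C12 and C13; C14 on C10; C15 on C4), and silylation of 11 is taken to give the (1Z)-bromodiene (oxygen cis to bromine).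

**Route**

Step 1
Reactants: 1 (S)-carvone
Product: 3 (1S,2S,5S)-2-methyl-5-(prop-1-en-2-yl)cyclohexan-1-ol, via trans-dihydrocarvone 2 (not isolated)
Conditions: Li, NH3(l), t-BuOH, THF, −78 to −33 °C; NH4Cl
Reagents that add atoms: none
Why: Dissolving-metal (Birch-type) reduction of the enone and then of the ketone gives the thermodynamically preferred all-equatorial alcohol, so C4 (methyl) and C3 (hydroxyl, trans to methyl) are set by the bought carvone stereocentre.

Step 2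
Reactants: 3 (1S,2S,5S)-2-methyl-5-(prop-1-en-2-yl)cyclohexan-1-ol
Product: 4 1-methoxy-4-({[(1S,2S,5S)-2-methyl-5-(prop-1-en-2-yl)cyclohexyl]oxy}methyl)benzene
Conditions: NaH, 4-MeOC6H4CH2Cl, Bu4NI (cat.), DMF, 0 to 25 °C
Reagents that add atoms: 4-methoxybenzyl chloride, COc1ccc(CCl)cc1
Why: Williamson etherification protects the future C3 hydroxyl as a PMB ether that survives base, hydride, fluoride and Pd and is removed oxidatively at the end.

Step 3
Reactants: 4 1-methoxy-4-({[(1S,2S,5S)-2-methyl-5-(prop-1-en-2-yl)cyclohexyl]oxy}methyl)benzene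
Product: 6 (1S,3S,4S)-3-[(4-methoxybenzyl)oxy]-4-methylcyclohexyl acetate, via methoxy hydroperoxide 5 (not isolated)
Conditions: O3, CH2Cl2–MeOH, NaHCO3, −78 °C; then Ac2O, Et3N, DMAP, 0 to 25 °C
Reagents that add atoms: ozone, O=[O+][O-]; methanol, CO
Why: Ozonolysis in methanol followed by Criegee rearrangement of the peracetate moves the ring carbon from C to O with retention, replacing isopropenyl by acetoxy.

Step 4
Reactants: 6 (1S,3S,4S)-3-[(4-methoxybenzyl)oxy]-4-methylcyclohexyl acetate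
Product: 7 (1S,3S,4S)-3-[(4-methoxybenzyl)oxy]-4-methylcyclohexan-1-ol
Conditions: K2CO3, MeOH, 25 °C
Reagents that add atoms: none
Why: Base-catalysed transesterification (methanolysis) frees the secondary alcohol without touching the ether.

Step 5
Reactants: 7 (1S,3S,4S)-3-[(4-methoxybenzyl)oxy]-4-methylcyclohexan-1-ol
Product: 8 (3S,4S)-3-[(4-methoxybenzyl)oxy]-4-methylcyclohexan-1-one
Conditions: Dess–Martin periodinane, NaHCO3, CH2Cl2, 25 °C
Reagents that add atoms: none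
Why: Dess–Martin oxidation gives the ketone (future C1) under buffered, non-basic conditions, so the β-alkoxy group is not eliminated.

Step 6
Reactants: 9 3-methylbut-2-enal
Product: 11 2-bromo-3-methylbut-2-enal, via dibromo aldehyde 10 (not isolated)
Conditions: Br2, CH2Cl2, 0 °C; then Et3N
Reagents that add atoms: bromine, BrBr
Why: Bromine addition and E1cB dehydrobromination is the standard α-bromination of an enal.

Step 7
Reactants: 11 2-bromo-3-methylbut-2-enal
Product: 12 {[(1Z)-2-bromo-3-methylbuta-1,3-dien-1-yl]oxy}tri(propan-2-yl)silane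
Conditions: i-Pr3SiOTf, Et3N, CH2Cl2, −78 to 0 °C
Reagents that add atoms: triisopropylsilyl trifluoromethanesulfonate, CC(C)[Si](OS(=O)(=O)C(F)(F)F)(C(C)C)C(C)C
Why: Soft enolisation (O-silylation, γ-deprotonation) through the s-trans silyloxyallyl cation gives the silyl dienol ether with oxygen cis to bromine.

Step 8
Reactants: 8 (3S,4S)-3-[(4-methoxybenzyl)oxy]-4-methylcyclohexan-1-one; 12 {[(1Z)-2-bromo-3-methylbuta-1,3-dien-1-yl]oxy}tri(propan-2-yl)silane
Product: 15 (2S,4S,5S)-5-[(4-methoxybenzyl)oxy]-4-methyl-2-{(1E)-3-methyl-1-[(triisopropylsilyl)oxy]buta-1,3-dien-2-yl}cyclohexan-1-one, via lithium enolate 13 (not isolated), via chlorozinc enolate 14 (not isolated)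
Conditions: LiN(i-Pr)2, THF, −78 °C; ZnCl2; then 12, Pd2(dba)3 (cat.), P(t-Bu)3, 25 °C
Reagents that add atoms: none
Why: Negishi-type Pd-catalysed α-alkenylation of the kinetic enolate (formed away from the alkoxy group) keeps the bromodiene geometry, and the epimerisable C6 centre settles equatorial, cis to the C4 methyl.

Step 9
Reactants: 15 (2S,4S,5S)-5-[(4-methoxybenzyl)oxy]-4-methyl-2-{(1E)-3-methyl-1-[(triisopropylsilyl)oxy]buta-1,3-dien-2-yl}cyclohexan-1-one
Product: 16 (1S,2S,4S,5S)-5-[(4-methoxybenzyl)oxy]-4-methyl-2-{(1E)-3-methyl-1-[(triisopropylsilyl)oxy]buta-1,3-dien-2-yl}-1-(prop-1-en-2-yl)cyclohexan-1-ol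
Conditions: CH2=C(CH3)MgBr, CeCl3, THF, −78 °C
Reagents that add atoms: isopropenylmagnesium bromide, CC(=C)[Mg]Br
Why: Organocerium 1,2-addition avoids enolisation and attacks equatorially, anti to the C6 substituent, giving the trans-dialkenyl carbinol with axial hydroxyl.

Step 10
Reactants: 16 (1S,2S,4S,5S)-5-[(4-methoxybenzyl)oxy]-4-methyl-2-{(1E)-3-methyl-1-[(triisopropylsilyl)oxy]buta-1,3-dien-2-yl}-1-(prop-1-en-2-yl)cyclohexan-1-ol
Product: 20 (3S,4S,6E,8R,10R)-10-acetoxy-3-(4-methoxybenzyloxy)-8-(triisopropylsilyloxy)germacra-6,11(13)-dien-1-one, via potassium alkoxide 17 (not isolated), via potassium enolate 18 (not isolated), via potassium ketol alkoxide 19 (not isolated)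
Conditions: KH, 18-crown-6, THF, 0 to 25 °C; then racemic 2-(phenylsulfonyl)-3-phenyloxaziridine, −78 °C; then Ac2O, −78 to 0 °C
Reagents that add atoms: 2-(phenylsulfonyl)-3-phenyloxaziridine, O=S(=O)(c1ccccc1)N1OC1c1ccccc1; acetic anhydride, CC(=O)OC(C)=O
Why: The anionic oxy-Cope [3,3]-sigmatropic rearrangement through the chair transition state (both alkenyl groups equatorial, silyloxy terminus pseudo-axial) forms C8–C9, the (6E)-alkene and 8R; Davis hydroxylation of the regiospecific enolate from the outer face of the ring then sets 10R, and the alkoxide is acetylated in situ.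

Step 11
Reactants: 20 (3S,4S,6E,8R,10R)-10-acetoxy-3-(4-methoxybenzyloxy)-8-(triisopropylsilyloxy)germacra-6,11(13)-dien-1-one
Product: 21 (3S,4S,6R,7S,8R,10R)-10-acetoxy-6,7-epoxy-3-(4-methoxybenzyloxy)-8-(triisopropylsilyloxy)germacr-11(13)-en-1-one
Conditions: mCPBA, NaHCO3, CH2Cl2, 0 °C
Reagents that add atoms: 3-chloroperbenzoic acid, OOC(=O)c1cccc(Cl)c1
Why: Prilezhaev epoxidation takes the more substituted diene double bond from the exposed outer face of the (E)-cyclodecene, setting C6 as R.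

Step 12
Reactants: 21 (3S,4S,6R,7S,8R,10R)-10-acetoxy-6,7-epoxy-3-(4-methoxybenzyloxy)-8-(triisopropylsilyloxy)germacr-11(13)-en-1-one
Product: 22 (3S,4S,6R,7S,8R,10R)-10-acetoxy-6-hydroxy-3-(4-methoxybenzyloxy)-8-(triisopropylsilyloxy)germacr-11(13)-en-1-one
Conditions: Pd2(dba)3·CHCl3 (cat.), P(n-Bu)3, HCO2H, Et3N, 1,4-dioxane, 25 °C
Reagents that add atoms: none
Why: Tsuji-type Pd/formate hydrogenolysis of the alkenyl oxirane ionises C7–O with inversion and delivers hydride to the more substituted allyl terminus, giving C7–H anti to the C6 oxygen (7S) and keeping the 11(13)-alkene.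

Step 13
Reactants: 22 (3S,4S,6R,7S,8R,10R)-10-acetoxy-6-hydroxy-3-(4-methoxybenzyloxy)-8-(triisopropylsilyloxy)germacr-11(13)-en-1-one
Product: 23 (3S,4S,6R,7S,8R,10R)-10-acetoxy-6,12-dihydroxy-3-(4-methoxybenzyloxy)-8-(triisopropylsilyloxy)germacr-11(13)-en-1-one
Conditions: SeO2 (cat.), t-BuOOH, CH2Cl2, 25 °C
Reagents that add atoms: tert-butyl hydroperoxide, CC(C)(C)OO
Why: Selenium dioxide allylic oxidation (ene reaction then [2,3]-shift) hydroxylates the isopropenyl methyl group C12 and touches no stereocentre.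

Step 14
Reactants: 23 (3S,4S,6R,7S,8R,10R)-10-acetoxy-6,12-dihydroxy-3-(4-methoxybenzyloxy)-8-(triisopropylsilyloxy)germacr-11(13)-en-1-one
Product: 24 (3S,4S,6R,7S,8R,10R)-10-acetoxy-3-(4-methoxybenzyloxy)-1-oxo-8-(triisopropylsilyloxy)germacr-11(13)-en-12,6-olide
Conditions: MnO2, CH2Cl2, 25 °C
Reagents that add atoms: none
Why: Oxidative lactonisation: MnO2 oxidises the allylic primary alcohol to the enal, which closes to the lactol on the C6 hydroxyl and is oxidised to the trans-fused α-methylene γ-lactone without any base.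

Step 15
Reactants: 24 (3S,4S,6R,7S,8R,10R)-10-acetoxy-3-(4-methoxybenzyloxy)-1-oxo-8-(triisopropylsilyloxy)germacr-11(13)-en-12,6-olide
Product: 25 (3S,4S,6R,7R,8R,10R)-10-acetoxy-8-hydroxy-3-(4-methoxybenzyloxy)-1-oxogermacr-11(13)-en-12,6-olide
Conditions: HF·pyridine, pyridine, THF, 25 °C
Reagents that add atoms: none
Why: Fluoride desilylation removes the secondary silyl ether while the PMB ether, acetate and lactone are inert (the C7 descriptor changes only through CIP priorities).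

Step 16
Reactants: 25 (3S,4S,6R,7R,8R,10R)-10-acetoxy-8-hydroxy-3-(4-methoxybenzyloxy)-1-oxogermacr-11(13)-en-12,6-olide
Product: 26 (3S,4S,6R,7S,8S,10R)-10-acetoxy-8-angeloyloxy-3-(4-methoxybenzyloxy)-1-oxogermacr-11(13)-en-12,6-olide
Conditions: angelic acid, PPh3, DIAD, toluene, 0 to 25 °C
Reagents that add atoms: angelic acid, C/C=C(C)\C(O)=O
Why: Mitsunobu esterification displaces the activated C8 oxygen by angelate with SN2 inversion (8R to 8S) under neutral conditions.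

Step 17
Reactants: 26 (3S,4S,6R,7S,8S,10R)-10-acetoxy-8-angeloyloxy-3-(4-methoxybenzyloxy)-1-oxogermacr-11(13)-en-12,6-olide
Product: 27 (3S,4S,6R,7S,8S,10R)-10-acetoxy-8-angeloyloxy-3-hydroxy-1-oxogermacr-11(13)-en-12,6-olide
Conditions: DDQ, CH2Cl2–pH 7 buffer, 0 °C
Reagents that add atoms: none
Why: Oxidative PMB cleavage by DDQ frees the C3 hydroxyl without acid or base, so the β-hydroxy ketone, tertiary acetate, angelate and α-methylene lactone survive.

**Compound list**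

1 | (S)-carvone | CC1=CC[C@@H](CC1=O)C(C)=C | starting material
2 | (2S,5S)-2-methyl-5-(prop-1-en-2-yl)cyclohexan-1-one (trans-dihydrocarvone) | CC(=C)[C@@H]1CC(=O)[C@@H](C)CC1 | intermediate (not isolated)
3 | (1S,2S,5S)-2-methyl-5-(prop-1-en-2-yl)cyclohexan-1-ol | CC(=C)[C@@H]1C[C@H](O)[C@@H](C)CC1 | intermediate
4 | 1-methoxy-4-({[(1S,2S,5S)-2-methyl-5-(prop-1-en-2-yl)cyclohexyl]oxy}methyl)benzene | CC(=C)[C@@H]1C[C@H](OCc2ccc(OC)cc2)[C@@H](C)CC1 | intermediate
5 | 1-methoxy-1-{(1S,3S,4S)-3-[(4-methoxybenzyl)oxy]-4-methylcyclohexyl}ethyl hydroperoxide (mixture at the new carbon) | CC(OC)(OO)[C@@H]1C[C@H](OCc2ccc(OC)cc2)[C@@H](C)CC1 | intermediate (not isolated)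
6 | (1S,3S,4S)-3-[(4-methoxybenzyl)oxy]-4-methylcyclohexyl acetate | CC(=O)O[C@@H]1C[C@H](OCc2ccc(OC)cc2)[C@@H](C)CC1 | intermediate
7 | (1S,3S,4S)-3-[(4-methoxybenzyl)oxy]-4-methylcyclohexan-1-ol | O[C@@H]1C[C@H](OCc2ccc(OC)cc2)[C@@H](C)CC1 | intermediate
8 | (3S,4S)-3-[(4-methoxybenzyl)oxy]-4-methylcyclohexan-1-one | O=C1C[C@H](OCc2ccc(OC)cc2)[C@@H](C)CC1 | intermediate
9 | 3-methylbut-2-enal (prenal) | CC(C)=CC=O | starting material
10 | 2,3-dibromo-3-methylbutanal | CC(C)(Br)C(Br)C=O | intermediate (not isolated)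
11 | 2-bromo-3-methylbut-2-enal | CC(C)=C(Br)C=O | intermediate
12 | {[(1Z)-2-bromo-3-methylbuta-1,3-dien-1-yl]oxy}tri(propan-2-yl)silane | C=C(C)/C(Br)=C/O[Si](C(C)C)(C(C)C)C(C)C | intermediate
13 | lithium (4S,5S)-5-[(4-methoxybenzyl)oxy]-4-methylcyclohex-1-en-1-olate | [Li]OC1=CC[C@H](C)[C@@H](OCc2ccc(OC)cc2)C1 | intermediate (not isolated)
14 | chlorozinc (4S,5S)-5-[(4-methoxybenzyl)oxy]-4-methylcyclohex-1-en-1-olate | Cl[Zn]OC1=CC[C@H](C)[C@@H](OCc2ccc(OC)cc2)C1 | intermediate (not isolated)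
15 | (2S,4S,5S)-5-[(4-methoxybenzyl)oxy]-4-methyl-2-{(1E)-3-methyl-1-[(triisopropylsilyl)oxy]buta-1,3-dien-2-yl}cyclohexan-1-one (silyloxy cis to the ring carbon) | O=C1C[C@H](OCc2ccc(OC)cc2)[C@@H](C)C[C@H]1/C(C(C)=C)=C\O[Si](C(C)C)(C(C)C)C(C)C | intermediate
16 | (1S,2S,4S,5S)-5-[(4-methoxybenzyl)oxy]-4-methyl-2-{(1E)-3-methyl-1-[(triisopropylsilyl)oxy]buta-1,3-dien-2-yl}-1-(prop-1-en-2-yl)cyclohexan-1-ol | C=C(C)[C@]1(O)C[C@H](OCc2ccc(OC)cc2)[C@@H](C)C[C@H]1/C(C(C)=C)=C\O[Si](C(C)C)(C(C)C)C(C)C | intermediate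
17 | potassium alkoxide of 16 | [K+].C=C(C)[C@]1([O-])C[C@H](OCc2ccc(OC)cc2)[C@@H](C)C[C@H]1/C(C(C)=C)=C\O[Si](C(C)C)(C(C)C)C(C)C | intermediate (not isolated)
18 | potassium (1(10)Z,3S,4S,6E,8R)-3-(4-methoxybenzyloxy)-8-(triisopropylsilyloxy)germacra-1(10),6,11(13)-trien-1-olate | [K+].[O-]/C1=C(/C)C[C@@H](O[Si](C(C)C)(C(C)C)C(C)C)/C(C(C)=C)=C/C[C@H](C)[C@@H](OCc2ccc(OC)cc2)C1 | intermediate (not isolated)
19 | potassium (3S,4S,6E,8R,10R)-3-(4-methoxybenzyloxy)-1-oxo-8-(triisopropylsilyloxy)germacra-6,11(13)-dien-10-olate | [K+].[O-][C@]1(C)C[C@@H](O[Si](C(C)C)(C(C)C)C(C)C)/C(C(C)=C)=C/C[C@H](C)[C@@H](OCc2ccc(OC)cc2)CC1=O | intermediate (not isolated)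
20 | (3S,4S,6E,8R,10R)-10-acetoxy-3-(4-methoxybenzyloxy)-8-(triisopropylsilyloxy)germacra-6,11(13)-dien-1-one | C=C(C)/C1=C\C[C@H](C)[C@@H](OCc2ccc(OC)cc2)CC(=O)[C@](C)(OC(C)=O)C[C@H]1O[Si](C(C)C)(C(C)C)C(C)C | intermediate
21 | (3S,4S,6R,7S,8R,10R)-10-acetoxy-6,7-epoxy-3-(4-methoxybenzyloxy)-8-(triisopropylsilyloxy)germacr-11(13)-en-1-one | C=C(C)[C@]12O[C@@H]1C[C@H](C)[C@@H](OCc3ccc(OC)cc3)CC(=O)[C@](C)(OC(C)=O)C[C@H]2O[Si](C(C)C)(C(C)C)C(C)C | intermediate
22 | (3S,4S,6R,7S,8R,10R)-10-acetoxy-6-hydroxy-3-(4-methoxybenzyloxy)-8-(triisopropylsilyloxy)germacr-11(13)-en-1-one | C=C(C)[C@H]1[C@H](O)C[C@H](C)[C@@H](OCc2ccc(OC)cc2)CC(=O)[C@](C)(OC(C)=O)C[C@H]1O[Si](C(C)C)(C(C)C)C(C)C | intermediate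
23 | (3S,4S,6R,7S,8R,10R)-10-acetoxy-6,12-dihydroxy-3-(4-methoxybenzyloxy)-8-(triisopropylsilyloxy)germacr-11(13)-en-1-one | C=C(CO)[C@H]1[C@H](O)C[C@H](C)[C@@H](OCc2ccc(OC)cc2)CC(=O)[C@](C)(OC(C)=O)C[C@H]1O[Si](C(C)C)(C(C)C)C(C)C | intermediate
24 | (3S,4S,6R,7S,8R,10R)-10-acetoxy-3-(4-methoxybenzyloxy)-1-oxo-8-(triisopropylsilyloxy)germacr-11(13)-en-12,6-olide | C=C1C(=O)O[C@@H]2C[C@H](C)[C@@H](OCc3ccc(OC)cc3)CC(=O)[C@](C)(OC(C)=O)C[C@@H](O[Si](C(C)C)(C(C)C)C(C)C)[C@@H]12 | intermediate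
25 | (3S,4S,6R,7R,8R,10R)-10-acetoxy-8-hydroxy-3-(4-methoxybenzyloxy)-1-oxogermacr-11(13)-en-12,6-olide | C=C1C(=O)O[C@@H]2C[C@H](C)[C@@H](OCc3ccc(OC)cc3)CC(=O)[C@](C)(OC(C)=O)C[C@@H](O)[C@@H]12 | intermediate
26 | (3S,4S,6R,7S,8S,10R)-10-acetoxy-8-angeloyloxy-3-(4-methoxybenzyloxy)-1-oxogermacr-11(13)-en-12,6-olide | C=C1C(=O)O[C@@H]2C[C@H](C)[C@@H](OCc3ccc(OC)cc3)CC(=O)[C@](C)(OC(C)=O)C[C@H](OC(=O)/C(C)=C\C)[C@@H]12 | intermediate
27 | (3S,4S,6R,7S,8S,10R)-10-acetoxy-8-angeloyloxy-3-hydroxy-1-oxogermacr-11(13)-en-12,6-olide (CNP0141210.5) | C=C1C(=O)O[C@@H]2C[C@H](C)[C@@H](O)CC(=O)[C@](C)(OC(C)=O)C[C@H](OC(=O)/C(C)=C\C)[C@@H]12 | target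

**Step count and risks**

Total step count: 17. Longest linear sequence: 15 (steps 1–5 and 8–17); steps 6–7 make the bromodiene.

The stereochemical outcome at C8, C10, C6 and C7 rests on a chair transition state and outer-face attack on the ten-membered ring; this is a model-based prediction, not a verified result.

Most likely to fail, first: step 8. The bromodiene is a hindered, electron-rich alkenyl bromide, and the product has an acidic doubly activated C6–H that could be alkenylated again or isomerise into conjugation. The fallback reverses the polarity of the coupling. It sets out from 8: LiN(i-Pr)2 and Me3SiCl give the kinetic trimethylsilyl enol ether F1, and N-bromosuccinimide converts this into the bromo ketone F2. In parallel 12 is turned by t-BuLi and ZnCl2 into the dienylzinc chloride F3. A NiCl2(dme)/2,2′-bipyridine Negishi coupling of F2 with F3 then gives the dienyl ketone and comes back to the route at 15.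

Second: step 10. The alkoxide could pull the silyl group off the nearby enol ether oxygen, the pseudo-axial silyloxy group could erode the chair preference at C8, and three operations run in one flask. The fallback avoids any free alkoxide or enolate. It sets out from 16, which is silylated with N-(trimethylsilyl)imidazole to the trimethylsilyl ether F4. Heating F4 in 1,2-dichlorobenzene at about 200 °C effects a neutral siloxy-Cope rearrangement to the ten-membered trimethylsilyl enol ether F5. Pb(OAc)4 then α-acetoxylates F5 from the outer face and gives the tertiary acetate directly, coming back to the route at 20.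

Third: step 16. The hindered C8 alcohol may eliminate instead of being displaced, and the phosphine may add to the α-methylene lactone or isomerise angelate to tiglate.

Further compounds
F1 | step 8 | {[(4S,5S)-5-[(4-methoxybenzyl)oxy]-4-methylcyclohex-1-en-1-yl]oxy}trimethylsilane | C[Si](C)(C)OC1=CC[C@H](C)[C@@H](OCc2ccc(OC)cc2)C1
F2 | step 8 | (4S,5S)-2-bromo-5-[(4-methoxybenzyl)oxy]-4-methylcyclohexan-1-one (both C2 epimers) | O=C1C[C@H](OCc2ccc(OC)cc2)[C@@H](C)CC1Br
F3 | step 8 | chloro{(1Z)-3-methyl-1-[(triisopropylsilyl)oxy]buta-1,3-dien-2-yl}zinc | C=C(C)/C([Zn]Cl)=C/O[Si](C(C)C)(C(C)C)C(C)C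
F4 | step 10 | {[(1S,2S,4S,5S)-5-[(4-methoxybenzyl)oxy]-4-methyl-2-{(1E)-3-methyl-1-[(triisopropylsilyl)oxy]buta-1,3-dien-2-yl}-1-(prop-1-en-2-yl)cyclohexyl]oxy}trimethylsilane | C=C(C)[C@]1(O[Si](C)(C)C)C[C@H](OCc2ccc(OC)cc2)[C@@H](C)C[C@H]1/C(C(C)=C)=C\O[Si](C(C)C)(C(C)C)C(C)C
F5 | step 10 | (1(10)Z,3S,4S,6E,8R)-3-(4-methoxybenzyloxy)-8-(triisopropylsilyloxy)-1-(trimethylsilyloxy)germacra-1(10),6,11(13)-triene | C[Si](C)(C)O/C1=C(/C)C[C@@H](O[Si](C(C)C)(C(C)C)C(C)C)/C(C(C)=C)=C/C[C@H](C)[C@@H](OCc2ccc(OC)cc2)C1
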